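**Retrosynthetic overview**
- Feature: in the cis-fused hexahydrocyclopenta[c]isoxazole core, the N1–C6a and C3–C3a bonds stand cis on the neighbouring cyclopentane carbons C6a and C3a. This is an N=C=O unit laid across cyclopentene, i.e. β-lactam 5 with its carbonyl carbon as the later C3.
- Disconnections, backwards: C3–H (hemiketal reduction, sets C3 last); O2–C3 and N1–O2 (N-oxygenation of a secondary amine, hemiketal closure); N1–CH2 (reductive amination with (Z)-aldehyde 15); C3–octyl (Grignard opening of N-Boc lactam 6); finally the lactam (isocyanate [2+2], lipase resolution).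
- Ring order: the azetidinone ring is built first on the cyclopentane (step 1) and opened again in step 8; the isoxazolidine ring is closed in step 12 and fixed in step 13.
- Both side chains come from one building block, 3-(8-bromooctyl)pyridine 10; the (Z)-alkene comes from alkyne semihydrogenation.

Key step: step 1

Assumption: Candida antarctica lipase B is taken to hydrolyse the (1R,5S) lactam, as is usual for cis cycloalkane-fused β-lactams, so that the (1S,5R) lactam is the one left unreacted.

**Route**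

Step 1
Reactants: 1 cyclopentene; 2 chlorosulfonyl isocyanate
Product: 4 cis-6-azabicyclo[3.2.0]heptan-7-one (racemate), via N-chlorosulfonyl β-lactam 3 (not isolated)
Conditions: CH2Cl2, 0 °C → rt; then aq. Na2SO3, NaOH to pH 7–8, 0 °C
Reagents that add atoms: none
Why: The C=C of cyclopentene attacks the strongly electrophilic central carbon of chlorosulfonyl isocyanate and the nitrogen closes onto the neighbouring carbon, in one asynchronous event or through a short-lived 1,4-dipole, so that C1–C7 (the later C3a–C3 bond) and C5–N6 (the later C6a–N1 bond) form on one face of the alkene; aqueous sulfite then reduces the S–Cl bond and the N-sulfinate loses SO2 to leave the NH lactam. The closest known reaction type is the isocyanate–alkene [2+2] cycloaddition of chlorosulfonyl isocyanate with simple cycloalkenes, followed by reductive N-desulfonylation. The four-membered azetidinone ring is closed by the cycloaddition itself, as a suprafacial annulation onto the ring double bond and not by cyclisation of a tether. The two new stereocentres C1 and C5 are forced cis by the ring fusion, because a trans-fused azetidinone on a five-membered ring is out of reach; cyclopentene is symmetrical, so the lactam forms as a racemate and its absolute configuration is left to step 2. The step needs chemoselectivity for cycloaddition over the ene-type path to an unsaturated N-chlorosulfonyl amide, which the unhindered disubstituted alkene and the mild temperature should secure; there is no regiochemical issue.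

Step 2
Reactants: 4 cis-6-azabicyclo[3.2.0]heptan-7-one (racemate)
Product: 5 (1S,5R)-6-azabicyclo[3.2.0]heptan-7-one
Conditions: immobilised Candida antarctica lipase B, H2O (0.5–1 equiv), iPr2O, 65 °C, run slightly past half conversion; filter off enzyme and precipitated amino acid
Reagents that add atoms: none
Why: Lipase-catalysed enantioselective hydrolytic ring opening (kinetic resolution) should consume the (1R,5S) lactam as acyl donor and leave the (1S,5R) lactam in solution; no stereocentre is made, the absolute configuration of both ring-fusion carbons is selected here.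

Step 3
Reactants: 5 (1S,5R)-6-azabicyclo[3.2.0]heptan-7-one
Product: 6 tert-butyl (1S,5R)-7-oxo-6-azabicyclo[3.2.0]heptane-6-carboxylate
Conditions: Boc2O, Et3N, DMAP (cat.), MeCN, rt
Reagents that add atoms: di-tert-butyl dicarbonate, CC(C)(C)OC(=O)OC(=O)OC(C)(C)C
Why: DMAP-catalysed N-acylation of the lactam nitrogen gives the N-Boc lactam, an imide-like acyl donor that a Grignard reagent can open.

Step 4
Reactants: 7 3-methylpyridine; 8 1,7-dibromoheptane
Product: 10 3-(8-bromooctyl)pyridine, via 3-picolyllithium 9 (not isolated)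
Conditions: LiN(iPr)2, THF, –78 °C; then cannulate into 8 (3 equiv), THF, –78 → 0 °C; use freshly purified or keep cold in solution
Reagents that add atoms: none
Why: Lateral lithiation of the picoline methyl group followed by SN2 alkylation, with inverse addition to excess dibromide to suppress double alkylation.

Step 5
Reactants: 11 pent-4-yn-1-ol; 10 3-(8-bromooctyl)pyridine
Product: 13 13-(pyridin-3-yl)tridec-4-yn-1-ol, via dilithiated pent-4-yn-1-ol 12 (not isolated)
Conditions: n-BuLi (2 equiv per 11), THF/DMPU, –78 → 0 °C; then 10, 0 °C → rt; H2O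
Reagents that add atoms: none
Why: C-alkylation of an alkynol dianion (acetylide SN2 on a primary bromide), the acetylide carbon being far more nucleophilic than the lithium alkoxide.

Step 6
Reactants: 13 13-(pyridin-3-yl)tridec-4-yn-1-ol
Product: 14 (4Z)-13-(pyridin-3-yl)tridec-4-en-1-ol
Conditions: H2 (1 atm), Pd/CaCO3 poisoned with Pb(OAc)2 (Lindlar catalyst), quinoline, EtOAc, rt, stopped at one equivalent of H2
Reagents that add atoms: none
Why: Lindlar semihydrogenation delivers both hydrogens syn on the poisoned Pd surface and so sets the (Z)-alkene; the pyridine ring is not reduced.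

Step 7
Reactants: 14 (4Z)-13-(pyridin-3-yl)tridec-4-en-1-ol
Product: 15 (4Z)-13-(pyridin-3-yl)tridec-4-enal
Conditions: (COCl)2, DMSO, CH2Cl2, –78 °C; Et3N, –78 → 0 °C
Reagents that add atoms: none
Why: Swern oxidation stops at the aldehyde and leaves the pyridine and the (Z)-alkene untouched.

Step 8
Reactants: 10 3-(8-bromooctyl)pyridine; 6 tert-butyl (1S,5R)-7-oxo-6-azabicyclo[3.2.0]heptane-6-carboxylate
Product: 17 tert-butyl N-[(1R,2S)-2-[9-(pyridin-3-yl)nonanoyl]cyclopentyl]carbamate, via 8-(pyridin-3-yl)octylmagnesium bromide 16 (not isolated)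
Conditions: Mg turnings (I2-activated), LiCl, THF, 25 °C; then add to 6, THF, –78 → –40 °C; AcOH, –78 °C
Reagents that add atoms: none
Why: Grignard acyl substitution on an N-Boc β-lactam: addition to the strained, carbamate-activated carbonyl and ring opening with loss of the Boc-stabilised nitrogen should give the cis β-(Boc-amino) ketone with both stereocentres carried over, the pyridine ring being inert to an alkylmagnesium halide without N-activation.

Step 9
Reactants: 17 tert-butyl N-[(1R,2S)-2-[9-(pyridin-3-yl)nonanoyl]cyclopentyl]carbamate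
Product: 18 1-[(1S,2R)-2-aminocyclopentyl]-9-(pyridin-3-yl)nonan-1-one dihydrochloride
Conditions: HCl (4 M in dioxane), CH2Cl2, 0 °C, short reaction time; evaporate
Reagents that add atoms: hydrogen chloride, Cl
Why: Acidolysis of the Boc carbamate (loss of the tert-butyl cation, then decarboxylation); keeping the product as its salt guards the β-amino ketone against self-condensation and base-mediated epimerisation at the ketone α-carbon.

Step 10
Reactants: 18 1-[(1S,2R)-2-aminocyclopentyl]-9-(pyridin-3-yl)nonan-1-one dihydrochloride; 15 (4Z)-13-(pyridin-3-yl)tridec-4-enal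
Product: 20 1-[(1S,2R)-2-{[(4Z)-13-(pyridin-3-yl)tridec-4-en-1-yl]amino}cyclopentyl]-9-(pyridin-3-yl)nonan-1-one, via aldimine 19 (not isolated)
Conditions: Et3N (2 equiv), NaBH(OAc)3, ClCH2CH2Cl, 0 °C → rt, hydride present from the start
Reagents that add atoms: none
Why: Direct reductive amination: NaBH(OAc)3 reduces the aldimine as it forms but not the dialkyl ketone, and the α-branched primary amine should stop at monoalkylation.

Step 11
Reactants: 20 1-[(1S,2R)-2-{[(4Z)-13-(pyridin-3-yl)tridec-4-en-1-yl]amino}cyclopentyl]-9-(pyridin-3-yl)nonan-1-one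
Product: 21 1-[(1S,2R)-2-{(benzoyloxy)[(4Z)-13-(pyridin-3-yl)tridec-4-en-1-yl]amino}cyclopentyl]-9-(pyridin-3-yl)nonan-1-one
Conditions: (PhCO2)2, K2HPO4, DMF, rt
Reagents that add atoms: dibenzoyl peroxide, O=C(OOC(=O)c1ccccc1)c1ccccc1
Why: Electrophilic N-oxygenation of a secondary amine by dibenzoyl peroxide (substitution at the peroxide oxygen) gives the O-benzoylhydroxylamine and stops there, while the far less nucleophilic pyridines and the alkene should not react.

Step 12
Reactants: 21 1-[(1S,2R)-2-{(benzoyloxy)[(4Z)-13-(pyridin-3-yl)tridec-4-en-1-yl]amino}cyclopentyl]-9-(pyridin-3-yl)nonan-1-one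
Product: 23 (3aS,6aR)-3-[8-(pyridin-3-yl)octyl]-1-[(4Z)-13-(pyridin-3-yl)tridec-4-en-1-yl]hexahydro-1H-cyclopenta[c][1,2]oxazol-3-ol (both C3 epimers), via N-hydroxy amino ketone 22 (not isolated)
Conditions: K2CO3, MeOH, 0 °C → rt
Reagents that add atoms: none
Why: Methanolysis of the activated N–O benzoate (transesterification) frees the N-hydroxy group, which adds to the cis ketone (5-exo-trig hemiketalisation) to close the isoxazolidine ring; any trans epimer at the ketone α-carbon can equilibrate under the carbonate and should drain into the same cis-fused hemiketal.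

Step 13
Reactants: 23 (3aS,6aR)-3-[8-(pyridin-3-yl)octyl]-1-[(4Z)-13-(pyridin-3-yl)tridec-4-en-1-yl]hexahydro-1H-cyclopenta[c][1,2]oxazol-3-ol
Product: 24 (3S,3aS,6aR)-3-[8-(pyridin-3-yl)octyl]-1-[(4Z)-13-(pyridin-3-yl)tridec-4-en-1-yl]hexahydro-1H-cyclopenta[c][1,2]oxazole
Conditions: Et3SiH (5 equiv), BF3·OEt2 (5 equiv), CH2Cl2, –78 → –20 °C; aq. NaHCO3
Reagents that add atoms: none
Why: Ionic hydrogenation of a cyclic hemiketal (lactol-to-cyclic-ether reduction): BF3 ionises C3–OH to the O2=C3 oxocarbenium ion and Et3SiH should deliver hydride to the convex face of the cis-fused bicycle, the face of H3a and H6a, which puts H3 cis to both and the octyl chain on the concave face, i.e. (3S); the excess BF3·OEt2 covers the two pyridines and N1, and the isolated (Z)-alkene is not reduced.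

**Compound list**
1 | cyclopentene | C1=CCCC1 | starting material
2 | chlorosulfonyl isocyanate | O=C=NS(=O)(=O)Cl | starting material
3 | cis-7-oxo-6-azabicyclo[3.2.0]heptane-6-sulfonyl chloride (racemate, one enantiomer drawn) | O=C1N(S(=O)(=O)Cl)[C@@H]2CCC[C@H]12 | intermediate
4 | cis-6-azabicyclo[3.2.0]heptan-7-one (racemate, (1S,5R) enantiomer drawn) | O=C1N[C@@H]2CCC[C@H]12 | intermediate
5 | (1S,5R)-6-azabicyclo[3.2.0]heptan-7-one | O=C1N[C@@H]2CCC[C@H]12 | intermediate
6 | tert-butyl (1S,5R)-7-oxo-6-azabicyclo[3.2.0]heptane-6-carboxylate | O=C1N(C(=O)OC(C)(C)C)[C@@H]2CCC[C@H]12 | intermediate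
7 | 3-methylpyridine | Cc1cccnc1 | starting material
8 | 1,7-dibromoheptane | BrCCCCCCCBr | starting material
9 | (pyridin-3-yl)methyllithium | [Li]Cc1cccnc1 | intermediate
10 | 3-(8-bromooctyl)pyridine | BrCCCCCCCCc1cccnc1 | intermediate
11 | pent-4-yn-1-ol | OCCCC#C | starting material
12 | lithium 5-lithiopent-4-yn-1-olate | [Li]OCCCC#C[Li] | intermediate
13 | 13-(pyridin-3-yl)tridec-4-yn-1-ol | OCCCC#CCCCCCCCCc1cccnc1 | intermediate
14 | (4Z)-13-(pyridin-3-yl)tridec-4-en-1-ol | OCCC/C=C\CCCCCCCCc1cccnc1 | intermediate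
15 | (4Z)-13-(pyridin-3-yl)tridec-4-enal | O=CCC/C=C\CCCCCCCCc1cccnc1 | intermediate
16 | 8-(pyridin-3-yl)octylmagnesium bromide | Br[Mg]CCCCCCCCc1cccnc1 | intermediate
17 | tert-butyl N-[(1R,2S)-2-[9-(pyridin-3-yl)nonanoyl]cyclopentyl]carbamate | CC(C)(C)OC(=O)N[C@@H]1CCC[C@@H]1C(=O)CCCCCCCCc1cccnc1 | intermediate
18 | 1-[(1S,2R)-2-aminocyclopentyl]-9-(pyridin-3-yl)nonan-1-one dihydrochloride | Cl.Cl.N[C@@H]1CCC[C@@H]1C(=O)CCCCCCCCc1cccnc1 | intermediate
19 | aldimine of 18 (free base) with 15 | C(CC/C=C\CCCCCCCCc1cccnc1)=N[C@@H]1CCC[C@@H]1C(=O)CCCCCCCCc1cccnc1 | intermediate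
20 | 1-[(1S,2R)-2-{[(4Z)-13-(pyridin-3-yl)tridec-4-en-1-yl]amino}cyclopentyl]-9-(pyridin-3-yl)nonan-1-one | C(CC/C=C\CCCCCCCCc1cccnc1)N[C@@H]1CCC[C@@H]1C(=O)CCCCCCCCc1cccnc1 | intermediate
21 | 1-[(1S,2R)-2-{(benzoyloxy)[(4Z)-13-(pyridin-3-yl)tridec-4-en-1-yl]amino}cyclopentyl]-9-(pyridin-3-yl)nonan-1-one | C(CC/C=C\CCCCCCCCc1cccnc1)N(OC(=O)c1ccccc1)[C@@H]1CCC[C@@H]1C(=O)CCCCCCCCc1cccnc1 | intermediate
22 | 1-[(1S,2R)-2-{hydroxy[(4Z)-13-(pyridin-3-yl)tridec-4-en-1-yl]amino}cyclopentyl]-9-(pyridin-3-yl)nonan-1-one | C(CC/C=C\CCCCCCCCc1cccnc1)N(O)[C@@H]1CCC[C@@H]1C(=O)CCCCCCCCc1cccnc1 | intermediate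
23 | (3aS,6aR)-3-[8-(pyridin-3-yl)octyl]-1-[(4Z)-13-(pyridin-3-yl)tridec-4-en-1-yl]hexahydro-1H-cyclopenta[c][1,2]oxazol-3-ol (C3 epimers) | C(CC/C=C\CCCCCCCCc1cccnc1)N1OC(O)(CCCCCCCCc2cccnc2)[C@H]2CCC[C@H]21 | intermediate
24 | (3S,3aS,6aR)-3-[8-(pyridin-3-yl)octyl]-1-[(4Z)-13-(pyridin-3-yl)tridec-4-en-1-yl]hexahydro-1H-cyclopenta[c][1,2]oxazole | C(=C/CCCN1O[C@@H](CCCCCCCCc2cccnc2)[C@H]2CCC[C@H]21)/CCCCCCCCc1cccnc1 | target

**Step count**
Total: 13 steps. Longest linear sequence: 9 steps (steps 1, 2, 3, 8, 9, 10, 11, 12, 13, from cyclopentene).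

**Steps most likely to fail**

1. Step 13. The three basic nitrogens may tie up the Lewis acid so that ionisation of the hemiketal is slow, and hydride delivery to the oxocarbenium ion may not be face-selective enough. The fallback sets out from 17 and comes back at 24; it sets the carbinol centre by catalyst control and closes the ring by SN2 with inversion.
   - Corey–Bakshi–Shibata reduction of 17 ((S)-2-methyl-CBS-oxazaborolidine, BH3·SMe2 in excess, THF, –20 °C; the catalyst enantiomer is the one that treats the cyclopentyl side as the large group) should give tert-butyl N-[(1R,2S)-2-[(1R)-1-hydroxy-9-(pyridin-3-yl)nonyl]cyclopentyl]carbamate F1.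
   - HCl in dioxane/MeOH removes the Boc group and any pyridine–borane adduct to give (1R)-1-[(1S,2R)-2-aminocyclopentyl]-9-(pyridin-3-yl)nonan-1-ol dihydrochloride F2.
   - Reductive amination with 15 (Et3N, NaBH(OAc)3) passes through the aldimine of the amino alcohol F3 and gives (1R)-1-[(1S,2R)-2-{[(4Z)-13-(pyridin-3-yl)tridec-4-en-1-yl]amino}cyclopentyl]-9-(pyridin-3-yl)nonan-1-ol F4.
   - (PhCO2)2/K2HPO4 in DMF gives the N-benzoyloxy amino alcohol F5, and MsCl/Et3N at 0 °C converts its carbinol into the mesylate F6.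
   - K2CO3 in MeOH then removes the benzoate, and the N-hydroxy mesylate F7 closes by intramolecular O-alkylation (5-exo-tet, inversion at the carbinol carbon, (R) to (3S)) to 24.

2. Step 8. The Grignard reagent may add a second time to the ketone as it is released, or act as a base and epimerise the ketone α-carbon; magnesium insertion may also be sluggish because the pyridine nitrogen binds the metal. The fallback sets out from 6 and 10 and comes back at 17; it replaces the acyl substitution by a Fukuyama coupling, which is non-basic and cannot over-add.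
   - LiOH in THF/H2O at 0 °C opens 6 to (1S,2R)-2-[(tert-butoxycarbonyl)amino]cyclopentane-1-carboxylic acid F8.
   - EtSH, EDC·HCl and catalytic DMAP give S-ethyl (1S,2R)-2-[(tert-butoxycarbonyl)amino]cyclopentane-1-carbothioate F9.
   - Zinc dust with LiCl in THF at 50 °C inserts into 10 to give [8-(pyridin-3-yl)octyl]zinc bromide F10.
   - Coupling of F9 with F10 under PdCl2(PPh3)2 in THF/toluene at rt should give 17.

3. Step 11. The hindered amine may be N-benzoylated instead of N-oxygenated, or the reaction may stall. The fallback sets out from 20 and comes back at 23; it reaches the hydroxylamine by Cope elimination.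
   - Conjugate addition of 20 to acrylonitrile (MeOH, 40 °C) gives the N-(2-cyanoethyl) tertiary amine F11.
   - mCPBA (1 equiv, CH2Cl2, –78 °C → rt) oxidises the aliphatic nitrogen much faster than the pyridines or the alkene, giving the N-oxide F12.
   - F12 undergoes Cope elimination at rt towards the cyanoethyl group; the ring hydrogen α to the ketone is trans to nitrogen and cannot take part in the syn elimination. This frees 22, which closes to 23.

**Further compounds**
F1 | step 13 | tert-butyl N-[(1R,2S)-2-[(1R)-1-hydroxy-9-(pyridin-3-yl)nonyl]cyclopentyl]carbamate | CC(C)(C)OC(=O)N[C@@H]1CCC[C@@H]1[C@H](O)CCCCCCCCc1cccnc1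
F2 | step 13 | (1R)-1-[(1S,2R)-2-aminocyclopentyl]-9-(pyridin-3-yl)nonan-1-ol dihydrochloride | Cl.Cl.N[C@@H]1CCC[C@@H]1[C@H](O)CCCCCCCCc1cccnc1
F3 | step 13 | aldimine of F2 (free base) with 15 | C(CC/C=C\CCCCCCCCc1cccnc1)=N[C@@H]1CCC[C@@H]1[C@H](O)CCCCCCCCc1cccnc1
F4 | step 13 | (1R)-1-[(1S,2R)-2-{[(4Z)-13-(pyridin-3-yl)tridec-4-en-1-yl]amino}cyclopentyl]-9-(pyridin-3-yl)nonan-1-ol | C(CC/C=C\CCCCCCCCc1cccnc1)N[C@@H]1CCC[C@@H]1[C@H](O)CCCCCCCCc1cccnc1
F5 | step 13 | (1R)-1-[(1S,2R)-2-{(benzoyloxy)[(4Z)-13-(pyridin-3-yl)tridec-4-en-1-yl]amino}cyclopentyl]-9-(pyridin-3-yl)nonan-1-ol | C(CC/C=C\CCCCCCCCc1cccnc1)N(OC(=O)c1ccccc1)[C@@H]1CCC[C@@H]1[C@H](O)CCCCCCCCc1cccnc1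
F6 | step 13 | (1R)-1-[(1S,2R)-2-{(benzoyloxy)[(4Z)-13-(pyridin-3-yl)tridec-4-en-1-yl]amino}cyclopentyl]-9-(pyridin-3-yl)nonyl methanesulfonate | C(CC/C=C\CCCCCCCCc1cccnc1)N(OC(=O)c1ccccc1)[C@@H]1CCC[C@@H]1[C@H](OS(C)(=O)=O)CCCCCCCCc1cccnc1
F7 | step 13 | (1R)-1-[(1S,2R)-2-{hydroxy[(4Z)-13-(pyridin-3-yl)tridec-4-en-1-yl]amino}cyclopentyl]-9-(pyridin-3-yl)nonyl methanesulfonate | C(CC/C=C\CCCCCCCCc1cccnc1)N(O)[C@@H]1CCC[C@@H]1[C@H](OS(C)(=O)=O)CCCCCCCCc1cccnc1
F8 | step 8 | (1S,2R)-2-[(tert-butoxycarbonyl)amino]cyclopentane-1-carboxylic acid | CC(C)(C)OC(=O)N[C@@H]1CCC[C@@H]1C(=O)O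
F9 | step 8 | S-ethyl (1S,2R)-2-[(tert-butoxycarbonyl)amino]cyclopentane-1-carbothioate | CC(C)(C)OC(=O)N[C@@H]1CCC[C@@H]1C(=O)SCC
F10 | step 8 | [8-(pyridin-3-yl)octyl]zinc bromide | Br[Zn]CCCCCCCCc1cccnc1
F11 | step 11 | 3-{[(1R,2S)-2-[9-(pyridin-3-yl)nonanoyl]cyclopentyl][(4Z)-13-(pyridin-3-yl)tridec-4-en-1-yl]amino}propanenitrile | C(CC/C=C\CCCCCCCCc1cccnc1)N(CCC#N)[C@@H]1CCC[C@@H]1C(=O)CCCCCCCCc1cccnc1
F12 | step 11 | N-oxide of F11 at the aliphatic nitrogen | C(CC/C=C\CCCCCCCCc1cccnc1)[N+]([O-])(CCC#N)[C@@H]1CCC[C@@H]1C(=O)CCCCCCCCc1cccnc1
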